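The carotenoid is cut at C11=C12 and C11'=C12' into a β-ring C15 ylide, the C10 trienedial and an ε-ring C15 ylide, so each hydroxyl receives its own acyl group. The route rests on the ε ring, whose C3' carbinol and C6' methine lie 1,4-trans across the C4'=C5' double bond. With C3' as ketone and C7' as ester, C6'-H is a vinylogous β-keto ester proton. One asymmetric transfer hydrogenation of C3'=O, run while C6' epimerises through the dienolate, should fix both centres from a racemate. The precursor is the racemic trimethylcyclohexenone ester obtained by annulating mesityl oxide with ethyl acetoacetate.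

Key step: step 2

Remark on the target: the SMILES reads as all-E (3R,3'R,6'R)-β,ε-carotene-3,3'-diol (lutein) with tetradecanoate on the β-ring O3 and hexadecanoate on the ε-ring O3'. Positions use carotenoid numbering (primed = ε half); fragment names use their own ring numbering.
Remark on configuration: O3' and C7' are trans on the ε ring, which is (1R,4R) in the ring ester. The descriptor at C6' stays R from ester to polyene because the priority order only rotates (C7' > C5' > C1' becomes C5' > C1' > C7').
Assumption: the sense of induction of the (R,R)-TsDPEN catalyst is carried over from aryl and alkynyl ketones to this cyclic enone. Commercial 11 is mainly the E isomer and its anion is delocalised, so the reagent geometry is not decisive.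

Step 1
Reactants: 1 mesityl oxide; 2 ethyl acetoacetate
Product: 5 racemic ethyl 2,6,6-trimethyl-4-oxocyclohex-2-ene-1-carboxylate, via Michael adduct 3 (not isolated), via cyclic ketol 4 (not isolated)
Conditions: ZnCl2 (0.2 equiv), toluene–heptane, reflux, Dean–Stark trap
Reagents that add atoms: none
Why: Lewis-acid-promoted Michael addition of the acetoacetate carbon to the β-carbon of 1 followed by intramolecular aldol condensation (a Robinson-type annulation) should give 5, because the keto group of 3 next to the ester enolises towards the ester-bearing carbon and therefore acts as the electrophile for the terminal methyl ketone, and C6' is formed racemic, which is what step 2 wants.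

Step 2
Reactants: 5 racemic ethyl 2,6,6-trimethyl-4-oxocyclohex-2-ene-1-carboxylate
Product: 7 ethyl (1R,4R)-4-hydroxy-2,6,6-trimethylcyclohex-2-ene-1-carboxylate, via ammonium dienolate 6 (not isolated)
Conditions: RuCl(p-cymene)[(R,R)-TsDPEN] (1 mol %), Et3N (4 equiv), DBU (0.2 equiv), HCO2H (1.5 equiv, added over 12 h), degassed MeCN, 35 °C, argon
Reagents that add atoms: none
Why: Proposed new method: free amine removes the C6' proton (alpha to the ester, gamma to the enone), so the enantiomers of 5 interconvert through the planar dienolate 6, while the ruthenium hydride generated from formate hands H− from Ru and H+ from the ligand NH2 to the C3' carbonyl in an outer-sphere six-membered transition state and loss of CO2 makes this irreversible. The closest known reaction type is the dynamic kinetic resolution of alpha-substituted beta-keto esters by Noyori asymmetric transfer hydrogenation; new here is that the labile centre is relayed to the carbonyl through the C4'=C5' double bond. No ring is closed and no skeletal bond is formed, only the C3'-H bond. C3' is controlled by the catalyst: with the (R,R) ligand the C4'=C5' alkene should take the place that an aryl or alkynyl group takes next to the p-cymene ring, which exposes the face leading to the R carbinol. C6' is controlled by which enantiomer reacts faster: the ester stands pseudoaxial to escape A(1,2) strain with the C5' methyl, the C1' methyl anti to it is then axial and blocks its own face of the carbonyl as in 3,3,5-trimethylcyclohexanone, so only in the 6'R ketone is the face chosen by the catalyst the open one (syn to the ester), which gives the trans product. The step needs 1,2- over 1,4-reduction and epimerisation faster than reduction: the fully substituted C5' slows conjugate hydride addition, the deconjugated tautomer is a dialkyl ketone of the kind this catalyst reduces sluggishly, slow dosing of HCO2H into excess amine keeps hydride supply rate-limiting, and once C3' is a carbinol C6'-H is no longer acidic enough to epimerise.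

Step 3
Reactants: 7 ethyl (1R,4R)-4-hydroxy-2,6,6-trimethylcyclohex-2-ene-1-carboxylate
Product: 8 ethyl (1R,4R)-4-[(tert-butyldimethylsilyl)oxy]-2,6,6-trimethylcyclohex-2-ene-1-carboxylate
Conditions: TBSCl, imidazole, DMF, rt
Reagents that add atoms: tert-butyldimethylsilyl chloride, CC(C)(C)[Si](C)(C)Cl
Why: Imidazole-promoted silylation of the only hydroxyl group touches no stereocentre, and the TBS ether should outlast the hydride, oxidation, carbanion and ylide steps that follow.

Step 4
Reactants: 8 ethyl (1R,4R)-4-[(tert-butyldimethylsilyl)oxy]-2,6,6-trimethylcyclohex-2-ene-1-carboxylate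
Product: 9 [(1R,4R)-4-[(tert-butyldimethylsilyl)oxy]-2,6,6-trimethylcyclohex-2-en-1-yl]methanol
Conditions: i-Bu2AlH (3 equiv), CH2Cl2, −78 → 0 °C; aq. potassium sodium tartrate work-up
Reagents that add atoms: none
Why: Exhaustive hydride reduction of the hindered ester to the primary alcohol avoids the uncertainty of halting at the aldehyde, and the non-basic low-temperature conditions leave C6' and the silyl ether alone.

Step 5
Reactants: 9 [(1R,4R)-4-[(tert-butyldimethylsilyl)oxy]-2,6,6-trimethylcyclohex-2-en-1-yl]methanol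
Product: 10 (1R,4R)-4-[(tert-butyldimethylsilyl)oxy]-2,6,6-trimethylcyclohex-2-ene-1-carbaldehyde (ε-ring C10 aldehyde)
Conditions: Dess–Martin periodinane, pyridine, CH2Cl2, 0 °C
Reagents that add atoms: none
Why: Dess–Martin oxidation buffered with pyridine is essentially neutral, so the β,γ-unsaturated aldehyde should neither epimerise at C6' nor move its double bond into conjugation, and it is carried on without chromatography.

Step 6
Reactants: 10 ε-ring C10 aldehyde; 11 triethyl (E)-3-methyl-4-phosphonocrotonate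
Product: 13 ethyl (2E,4E)-5-[(1R,4R)-4-[(tert-butyldimethylsilyl)oxy]-2,6,6-trimethylcyclohex-2-en-1-yl]-3-methylpenta-2,4-dienoate, via lithiated phosphonate 12 (not isolated)
Conditions: 11, LiN(SiMe3)2, DMPU, THF, −78 °C; then 10, −78 → 0 °C
Reagents that add atoms: 11 triethyl (E)-3-methyl-4-phosphonocrotonate, CCOC(=O)/C=C(C)/CP(=O)(OCC)OCC
Why: Vinylogous Horner–Wadsworth–Emmons olefination: the stabilised, weakly basic lithium phosphonate 12 should add to the aldehyde at low temperature faster than it removes the shielded tertiary C6'-H, reversible addition gives the E C7'=C8' bond, the E C9'=C10' isomer predominates and any 9'Z ester is removed by chromatography.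

Step 7
Reactants: 13 ε-ring C15 dienoate
Product: 14 (2E,4E)-5-[(1R,4R)-4-[(tert-butyldimethylsilyl)oxy]-2,6,6-trimethylcyclohex-2-en-1-yl]-3-methylpenta-2,4-dien-1-ol
Conditions: i-Bu2AlH (2.5 equiv), CH2Cl2, −78 °C; aq. potassium sodium tartrate work-up
Reagents that add atoms: none
Why: 1,2-Reduction of the dienoate with i-Bu2AlH gives the dienol without touching the diene, the ring alkene or the silyl ether.

Step 8
Reactants: 14 ε-ring C15 dienol
Product: 17 {(2E,4E)-5-[(1R,4R)-4-[(tert-butyldimethylsilyl)oxy]-2,6,6-trimethylcyclohex-2-en-1-yl]-3-methylpenta-2,4-dien-1-yl}triphenylphosphonium chloride, via allylic mesylate 15 (not isolated), via allylic chloride 16 (not isolated)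
Conditions: MsCl, LiCl, 2,4,6-collidine, DMF, 0 °C; crude chloride, then PPh3, MeCN, 40 °C
Reagents that add atoms: lithium chloride, [Li+].[Cl-]; triphenylphosphine, c1ccc(cc1)P(c1ccccc1)c1ccccc1
Why: Mesylation with in situ chloride displacement under collidine buffering and SN2 quaternisation of PPh3 at the primary carbon make the Wittig salt without the strong acid of the usual PPh3·HBr method, which the allylic C3' silyl ether would not tolerate.

Step 9
Reactants: 18 ketoisophorone
Product: 20 (4R,6R)-4-hydroxy-2,2,6-trimethylcyclohexan-1-one (actinol), via levodione 19 (not isolated)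
Conditions: ene-reductase OYE2, NADP+, D-glucose, glucose dehydrogenase, KH2PO4/K2HPO4 buffer pH 7, 30 °C; then levodione reductase (Corynebacterium aquaticum), NAD+, more D-glucose
Reagents that add atoms: none
Why: This is the established two-enzyme reduction of ketoisophorone: the ene-reductase adds hydrogen across the C=C bond to give the 6R dione, the carbonyl reductase then reduces only the unhindered C4 ketone, and its active site sets the 4R carbinol that becomes C3 of the target (C6 is erased in step 11).

Step 10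
Reactants: 20 actinol
Product: 21 (4R,6R)-4-[(tert-butyldimethylsilyl)oxy]-2,2,6-trimethylcyclohexan-1-one
Conditions: TBSCl, imidazole, DMF, rt
Reagents that add atoms: tert-butyldimethylsilyl chloride, CC(C)(C)[Si](C)(C)Cl
Why: Standard silylation masks the hydroxyl group against the amide base of step 11 and changes no stereocentre.

Step 11
Reactants: 21 (4R,6R)-4-[(tert-butyldimethylsilyl)oxy]-2,2,6-trimethylcyclohexan-1-one
Product: 23 (4R)-4-[(tert-butyldimethylsilyl)oxy]-2,6,6-trimethylcyclohex-1-en-1-yl trifluoromethanesulfonate, via lithium enolate 22 (not isolated)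
Conditions: LiN(i-Pr)2, THF, −78 → 0 °C; PhNTf2, 0 °C → rt
Reagents that add atoms: N-phenylbis(trifluoromethanesulfonimide), O=S(=O)(N(c1ccccc1)S(=O)(=O)C(F)(F)F)C(F)(F)F
Why: Only C6 carries an α-hydrogen, so deprotonation gives the single enolate 22, O-sulfonylation with PhNTf2 gives the tetrasubstituted enol triflate, and the silyloxy group is not β to the enolate carbon, so C4 (the future C3) is safe from elimination.

Step 12
Reactants: 24 (E)-3-methylpent-2-en-4-yn-1-ol
Product: 25 (2E,4E)-3-methyl-5-(tributylstannyl)penta-2,4-dien-1-ol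
Conditions: Bu3SnH (slow addition), PdCl2(PPh3)2 (2 mol %), THF, 0 °C
Reagents that add atoms: tributyltin hydride, CCCC[SnH](CCCC)CCCC
Why: Palladium-catalysed hydrostannation is a syn addition that places tin on the less hindered terminal alkyne carbon and so gives the E-alkenylstannane, the minor internal regioisomer being removed by chromatography.

Step 13
Reactants: 23 β-ring enol triflate; 25 dienylstannane
Product: 26 (2E,4E)-5-[(4R)-4-[(tert-butyldimethylsilyl)oxy]-2,6,6-trimethylcyclohex-1-en-1-yl]-3-methylpenta-2,4-dien-1-ol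
Conditions: Pd2(dba)3 (2.5 mol %), AsPh3 (20 mol %), NMP, 60 °C
Reagents that add atoms: none
Why: Stille coupling proceeds with retention of the stannane geometry, and the weakly donating AsPh3 ligand in polar NMP speeds up transmetalation enough for hindered 2,6,6-trimethylcyclohexenyl triflates, a substrate class on which this C6–C7 bond formation is known.

Step 14
Reactants: 26 β-ring C15 dienol
Product: 27 {(2E,4E)-5-[(4R)-4-hydroxy-2,6,6-trimethylcyclohex-1-en-1-yl]-3-methylpenta-2,4-dien-1-yl}triphenylphosphonium bromide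
Conditions: PPh3·HBr (1.3 equiv), MeOH, rt
Reagents that add atoms: triphenylphosphine hydrobromide, [Br-].c1ccc(cc1)[PH+](c1ccccc1)c1ccccc1
Why: Acid-mediated substitution of the dienylic alcohol by PPh3 at the primary terminus of the pentadienyl cation is the standard way to C15 Wittig salts, the small excess of acid in MeOH cleaves the TBS ether in the same operation, and the homoallylic C3 carbinol does not ionise.

Step 15
Reactants: 27 β-ring C15 phosphonium bromide; 28 (2E,4E,6E)-2,7-dimethylocta-2,4,6-trienedial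
Product: 30 (3R)-3-hydroxy-12'-apo-β-caroten-12'-al, via β-ring ylide 29 (not isolated)
Conditions: 28 (2.5 equiv), NaOMe, MeOH–CH2Cl2, 0 °C → rt (27 and base added slowly); then EtOH, reflux, dark
Reagents that add atoms: none
Why: Wittig olefination in which the excess of the symmetrical dialdehyde and the slow generation of ylide 29 favour reaction at one formyl group only, and the strained 11Z isomer relaxes to the E form on heating.

Step 16
Reactants: 30 (3R)-3-hydroxy-12'-apo-β-caroten-12'-al; 31 myristoyl chloride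
Product: 32 (3R)-3-(tetradecanoyloxy)-12'-apo-β-caroten-12'-al
Conditions: 31, pyridine, DMAP (cat.), CH2Cl2, 0 °C → rt
Reagents that add atoms: 31 myristoyl chloride, CCCCCCCCCCCCCC(=O)Cl
Why: DMAP-catalysed acylation of the only hydroxyl group with retention at C3, since the C–O bond is not involved, places the C14 acyl group on the β ring before the halves meet.

Step 17
Reactants: 17 ε-ring C15 phosphonium chloride; 32 (3R)-3-(tetradecanoyloxy)-12'-apo-β-caroten-12'-al
Product: 34 (3R,3'R,6'R)-3'-[(tert-butyldimethylsilyl)oxy]-β,ε-caroten-3-yl tetradecanoate, via ε-ring ylide 33 (not isolated)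
Conditions: 17, NaN(SiMe3)2, THF, −78 °C; then 32, −78 °C → rt; then heptane, reflux, dark, argon
Reagents that add atoms: none
Why: Wittig olefination with the preformed ylide 33, which should react with the polyenal much faster than with the secondary ester and is not basic enough to remove the bis-allylic C6'-H, forms C11'=C12', and heating converts the strained 11'Z isomer into the all-E polyene.

Step 18
Reactants: 34 (3R,3'R,6'R)-3'-[(tert-butyldimethylsilyl)oxy]-β,ε-caroten-3-yl tetradecanoate
Product: 35 (3R,3'R,6'R)-3'-hydroxy-β,ε-caroten-3-yl tetradecanoate (lutein 3-O-myristate)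
Conditions: Bu4NF, AcOH (1:1), THF, 0 °C → rt, dark
Reagents that add atoms: none
Why: Fluoride-induced desilylation buffered with AcOH avoids both the acid that would ionise the allylic C3'–O bond and the free alkoxide or hydroxide that would attack the myristate, so C3' keeps its configuration.

Step 19
Reactants: 35 lutein 3-O-myristate; 36 palmitoyl chloride
Product: 37 (3R,3'R,6'R)-3-(tetradecanoyloxy)-β,ε-caroten-3'-yl hexadecanoate (target)
Conditions: 36, pyridine, DMAP (cat.), CH2Cl2, 0 °C → rt, dark
Reagents that add atoms: 36 palmitoyl chloride, CCCCCCCCCCCCCCCC(=O)Cl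
Why: DMAP-catalysed acylation of the single free hydroxyl group in the presence of excess pyridine keeps the medium non-acidic, leaves the C3'–O bond intact and therefore gives the mixed diester with unambiguous placement of both acyl groups.

Compound list
1 | mesityl oxide | CC(=O)C=C(C)C | starting material
2 | ethyl acetoacetate | CCOC(=O)CC(C)=O | starting material
3 | ethyl 2-acetyl-3,3-dimethyl-5-oxohexanoate (racemic Michael adduct) | CCOC(=O)C(C(C)=O)C(C)(C)CC(C)=O | intermediate
4 | ethyl 2-hydroxy-2,6,6-trimethyl-4-oxocyclohexane-1-carboxylate (racemic ketol, isomer mixture) | CCOC(=O)C1C(C)(O)CC(=O)CC1(C)C | intermediate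
5 | racemic ethyl 2,6,6-trimethyl-4-oxocyclohex-2-ene-1-carboxylate | CCOC(=O)C1C(C)=CC(=O)CC1(C)C | intermediate
6 | triethylammonium 4-(ethoxycarbonyl)-3,5,5-trimethylcyclohexa-1,3-dien-1-olate (achiral dienolate) | CCOC(=O)C1=C(C)C=C([O-])CC1(C)C.CC[NH+](CC)CC | intermediate
7 | ethyl (1R,4R)-4-hydroxy-2,6,6-trimethylcyclohex-2-ene-1-carboxylate | O[C@H]1C=C(C)[C@H](C(=O)OCC)C(C)(C)C1 | intermediate
8 | ethyl (1R,4R)-4-[(tert-butyldimethylsilyl)oxy]-2,6,6-trimethylcyclohex-2-ene-1-carboxylate | CC(C)(C)[Si](C)(C)O[C@H]1C=C(C)[C@H](C(=O)OCC)C(C)(C)C1 | intermediate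
9 | [(1R,4R)-4-[(tert-butyldimethylsilyl)oxy]-2,6,6-trimethylcyclohex-2-en-1-yl]methanol | CC(C)(C)[Si](C)(C)O[C@H]1C=C(C)[C@H](CO)C(C)(C)C1 | intermediate
10 | (1R,4R)-4-[(tert-butyldimethylsilyl)oxy]-2,6,6-trimethylcyclohex-2-ene-1-carbaldehyde | CC(C)(C)[Si](C)(C)O[C@H]1C=C(C)[C@H](C=O)C(C)(C)C1 | intermediate
11 | triethyl (E)-3-methyl-4-phosphonocrotonate | CCOC(=O)/C=C(C)/CP(=O)(OCC)OCC | starting material
12 | lithium salt of the carbanion of 11 | [Li+].CCOC(=O)/C=C(C)/[CH-]P(=O)(OCC)OCC | intermediate
13 | ethyl (2E,4E)-5-[(1R,4R)-4-[(tert-butyldimethylsilyl)oxy]-2,6,6-trimethylcyclohex-2-en-1-yl]-3-methylpenta-2,4-dienoate | CC(C)(C)[Si](C)(C)O[C@H]1C=C(C)[C@H](/C=C/C(C)=C/C(=O)OCC)C(C)(C)C1 | intermediate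
14 | (2E,4E)-5-[(1R,4R)-4-[(tert-butyldimethylsilyl)oxy]-2,6,6-trimethylcyclohex-2-en-1-yl]-3-methylpenta-2,4-dien-1-ol | CC(C)(C)[Si](C)(C)O[C@H]1C=C(C)[C@H](/C=C/C(C)=C/CO)C(C)(C)C1 | intermediate
15 | methanesulfonate of 14 | CC(C)(C)[Si](C)(C)O[C@H]1C=C(C)[C@H](/C=C/C(C)=C/COS(C)(=O)=O)C(C)(C)C1 | intermediate
16 | tert-butyl({(1R,4R)-4-[(1E,3E)-5-chloro-3-methylpenta-1,3-dien-1-yl]-3,5,5-trimethylcyclohex-2-en-1-yl}oxy)dimethylsilane | CC(C)(C)[Si](C)(C)O[C@H]1C=C(C)[C@H](/C=C/C(C)=C/CCl)C(C)(C)C1 | intermediate
17 | {(2E,4E)-5-[(1R,4R)-4-[(tert-butyldimethylsilyl)oxy]-2,6,6-trimethylcyclohex-2-en-1-yl]-3-methylpenta-2,4-dien-1-yl}triphenylphosphonium chloride | CC(C)(C)[Si](C)(C)O[C@H]1C=C(C)[C@H](/C=C/C(C)=C/C[P+](c2ccccc2)(c2ccccc2)c2ccccc2)C(C)(C)C1.[Cl-] | intermediate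
18 | ketoisophorone (2,6,6-trimethylcyclohex-2-ene-1,4-dione) | CC1=CC(=O)CC(C)(C)C1=O | starting material
19 | (6R)-2,2,6-trimethylcyclohexane-1,4-dione (levodione) | O=C1[C@H](C)CC(=O)CC1(C)C | intermediate
20 | (4R,6R)-4-hydroxy-2,2,6-trimethylcyclohexan-1-one (actinol) | O=C1[C@H](C)C[C@@H](O)CC1(C)C | intermediate
21 | (4R,6R)-4-[(tert-butyldimethylsilyl)oxy]-2,2,6-trimethylcyclohexan-1-one | O=C1[C@H](C)C[C@@H](O[Si](C)(C)C(C)(C)C)CC1(C)C | intermediate
22 | lithium (4R)-4-[(tert-butyldimethylsilyl)oxy]-2,6,6-trimethylcyclohex-1-en-1-olate | [Li+].[O-]C1=C(C)C[C@@H](O[Si](C)(C)C(C)(C)C)CC1(C)C | intermediate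
23 | (4R)-4-[(tert-butyldimethylsilyl)oxy]-2,6,6-trimethylcyclohex-1-en-1-yl trifluoromethanesulfonate | O=S(=O)(OC1=C(C)C[C@@H](O[Si](C)(C)C(C)(C)C)CC1(C)C)C(F)(F)F | intermediate
24 | (E)-3-methylpent-2-en-4-yn-1-ol | OC/C=C(C)/C#C | starting material
25 | (2E,4E)-3-methyl-5-(tributylstannyl)penta-2,4-dien-1-ol | OC/C=C(C)/C=C/[Sn](CCCC)(CCCC)CCCC | intermediate
26 | (2E,4E)-5-[(4R)-4-[(tert-butyldimethylsilyl)oxy]-2,6,6-trimethylcyclohex-1-en-1-yl]-3-methylpenta-2,4-dien-1-ol | OC/C=C(C)/C=C/C1=C(C)C[C@@H](O[Si](C)(C)C(C)(C)C)CC1(C)C | intermediate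
27 | {(2E,4E)-5-[(4R)-4-hydroxy-2,6,6-trimethylcyclohex-1-en-1-yl]-3-methylpenta-2,4-dien-1-yl}triphenylphosphonium bromide | [Br-].c1ccc(cc1)[P+](c1ccccc1)(c1ccccc1)C/C=C(C)/C=C/C2=C(C)C[C@@H](O)CC2(C)C | intermediate
28 | (2E,4E,6E)-2,7-dimethylocta-2,4,6-trienedial | O=C/C(C)=C/C=C/C=C(C)/C=O | starting material
29 | ylide of 27 | c1ccc(cc1)P(c1ccccc1)(c1ccccc1)=C/C=C(C)/C=C/C2=C(C)C[C@@H](O)CC2(C)C | intermediate
30 | (3R)-3-hydroxy-12'-apo-β-caroten-12'-al | O=C/C(C)=C/C=C/C=C(C)/C=C/C=C(C)/C=C/C1=C(C)C[C@@H](O)CC1(C)C | intermediate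
31 | myristoyl chloride | CCCCCCCCCCCCCC(=O)Cl | starting material
32 | (3R)-3-(tetradecanoyloxy)-12'-apo-β-caroten-12'-al | O=C/C(C)=C/C=C/C=C(C)/C=C/C=C(C)/C=C/C1=C(C)C[C@@H](OC(=O)CCCCCCCCCCCCC)CC1(C)C | intermediate
33 | ylide of 17 | CC(C)(C)[Si](C)(C)O[C@H]1C=C(C)[C@H](/C=C/C(C)=C/C=P(c2ccccc2)(c2ccccc2)c2ccccc2)C(C)(C)C1 | intermediate
34 | (3R,3'R,6'R)-3'-[(tert-butyldimethylsilyl)oxy]-β,ε-caroten-3-yl tetradecanoate | CC(C)(C)[Si](C)(C)O[C@H]1C=C(C)[C@H](/C=C/C(C)=C/C=C/C(C)=C/C=C/C=C(C)/C=C/C=C(C)/C=C/C2=C(C)C[C@@H](OC(=O)CCCCCCCCCCCCC)CC2(C)C)C(C)(C)C1 | intermediate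
35 | (3R,3'R,6'R)-3'-hydroxy-β,ε-caroten-3-yl tetradecanoate | O[C@H]1C=C(C)[C@H](/C=C/C(C)=C/C=C/C(C)=C/C=C/C=C(C)/C=C/C=C(C)/C=C/C2=C(C)C[C@@H](OC(=O)CCCCCCCCCCCCC)CC2(C)C)C(C)(C)C1 | intermediate
36 | palmitoyl chloride | CCCCCCCCCCCCCCCC(=O)Cl | starting material
37 | (3R,3'R,6'R)-3-(tetradecanoyloxy)-β,ε-caroten-3'-yl hexadecanoate | CCCCCCCCCCCCCCCC(=O)O[C@H]1C=C(C)[C@H](/C=C/C(C)=C/C=C/C(C)=C/C=C/C=C(C)/C=C/C=C(C)/C=C/C2=C(C)C[C@@H](OC(=O)CCCCCCCCCCCCC)CC2(C)C)C(C)(C)C1 | target

Total step count: 19.
Longest linear sequence: 11 steps (steps 1–8, then 17–19). The β-ring branch reaches 32 in 7 steps (9, 10, 11, 13–16), and step 12 is a one-step side branch.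

Steps most likely to fail

1. Step 2 (the unprecedented step).
- What may go wrong: epimerisation at C6' may be slower than hydride transfer, so that both enantiomers are reduced and the trans/cis selectivity collapses. Conjugate reduction, reduction through the deconjugated tautomer, or weak enantioface discrimination at an enone that lacks an aryl group are the other ways to fail.
- Fallback (classical resolution, known chemistry), from 5 back to 7: Luche reduction of 5 (NaBH4, CeCl3·7H2O, MeOH, −40 °C) gives the racemic allylic alcohols. The racemic trans alcohol F1 is separated by chromatography from the racemic cis alcohol F2. Esterification of F1 with (S)-O-methylmandelic acid (DCC, DMAP, CH2Cl2) gives the (1R,4R) mandelate F3 and the (1S,4S) mandelate F4. These are separated by chromatography or crystallisation and assigned by the usual mandelate shielding model. Ethanolysis of F3 (K2CO3, EtOH, rt), which the neopentyl-type ring ester should survive, returns 7.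

2. Step 6.
- What may go wrong: enolisation of the hindered aldehyde by the phosphonate anion would erode C6', move the ring double bond into conjugation or expel silanolate. The C9'=C10' geometry may also leak.
- Fallback (base-free chain extension), from 10 back to 13: Takai olefination of 10 (CrCl2, CHI3, THF, 0 °C) gives the (E)-vinyl iodide F5 under essentially neutral conditions. The stannane ethyl (E)-3-(tributylstannyl)but-2-enoate F6 is made from ethyl but-2-ynoate by syn stannylcupration (Li[Bu3SnCuSPh], THF–MeOH, −78 °C). Stille coupling of F5 with F6 (PdCl2(MeCN)2, DMF, rt) forms C8'–C9' with both geometries retained and delivers 13.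

3. Step 8.
- What may go wrong: ionisation of the dienylic mesylate or chloride may scramble the C9'=C10' geometry, divert phosphine attack to the tertiary allylic terminus, or start loss of the allylic silyl ether.
- Fallback (reversal of polarity at C11'=C12'), from 14 and 32 back to 34: 14 is oxidised with MnO2 (CH2Cl2, rt) to the ε-ring C15 aldehyde F7. Compound 32 is reduced with NaBH4 (EtOH–THF, 0 °C) to the C25 alcohol F8, and PPh3·HBr (CH2Cl2–MeOH, rt) converts it into the C25 phosphonium bromide F9, so that acid is applied only to the acid-stable β half. Deprotonation of F9 with NaN(SiMe3)2 (THF, −78 °C), addition of F7 and thermal equilibration give 34.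

Further compounds
F1 | step 2 | racemic ethyl (1R*,4R*)-4-hydroxy-2,6,6-trimethylcyclohex-2-ene-1-carboxylate (trans) | O[C@H]1C=C(C)[C@H](C(=O)OCC)C(C)(C)C1.O[C@@H]1C=C(C)[C@@H](C(=O)OCC)C(C)(C)C1
F2 | step 2 | racemic ethyl (1R*,4S*)-4-hydroxy-2,6,6-trimethylcyclohex-2-ene-1-carboxylate (cis) | O[C@H]1C=C(C)[C@@H](C(=O)OCC)C(C)(C)C1.O[C@@H]1C=C(C)[C@H](C(=O)OCC)C(C)(C)C1
F3 | step 2 | ethyl (1R,4R)-4-{[(2S)-2-methoxy-2-phenylacetyl]oxy}-2,6,6-trimethylcyclohex-2-ene-1-carboxylate | CO[C@H](C(=O)O[C@H]1C=C(C)[C@H](C(=O)OCC)C(C)(C)C1)c1ccccc1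
F4 | step 2 | ethyl (1S,4S)-4-{[(2S)-2-methoxy-2-phenylacetyl]oxy}-2,6,6-trimethylcyclohex-2-ene-1-carboxylate | CO[C@H](C(=O)O[C@@H]1C=C(C)[C@@H](C(=O)OCC)C(C)(C)C1)c1ccccc1
F5 | step 6 | tert-butyl({(1R,4R)-4-[(E)-2-iodoethenyl]-3,5,5-trimethylcyclohex-2-en-1-yl}oxy)dimethylsilane | CC(C)(C)[Si](C)(C)O[C@H]1C=C(C)[C@H](/C=C/I)C(C)(C)C1
F6 | step 6 | ethyl (E)-3-(tributylstannyl)but-2-enoate | CCOC(=O)/C=C(C)/[Sn](CCCC)(CCCC)CCCC
F7 | step 8 | (2E,4E)-5-[(1R,4R)-4-[(tert-butyldimethylsilyl)oxy]-2,6,6-trimethylcyclohex-2-en-1-yl]-3-methylpenta-2,4-dienal | CC(C)(C)[Si](C)(C)O[C@H]1C=C(C)[C@H](/C=C/C(C)=C/C=O)C(C)(C)C1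
F8 | step 8 | (3R)-12'-hydroxy-12'-apo-β-caroten-3-yl tetradecanoate | OC/C(C)=C/C=C/C=C(C)/C=C/C=C(C)/C=C/C1=C(C)C[C@@H](OC(=O)CCCCCCCCCCCCC)CC1(C)C
F9 | step 8 | [(3R)-3-(tetradecanoyloxy)-12'-apo-β-caroten-12'-yl]triphenylphosphonium bromide | [Br-].c1ccc(cc1)[P+](c1ccccc1)(c1ccccc1)C/C(C)=C/C=C/C=C(C)/C=C/C=C(C)/C=C/C2=C(C)C[C@@H](OC(=O)CCCCCCCCCCCCC)CC2(C)C
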